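The ratio to watch is the rate constant to target over the rate constant to intermediate A times [reagent].

| flask | starting material | reagent | remark | time |
|---|---|---|---|---|
| north-west | 0.050 M | 0.0750 M | a single well-mixed tank run continuously and read at steady state, 12 min in it on average |  |
| north-east | 0.050 M | 0.0750 M | a closed flask charged with all of it at once and left for 12 min | 12 min |
| west | 0.050 M | 0.0750 M | a tube with plug flow, the mixed feed as stated, residence time 12 min | 12 min |
| south | 0.050 M | 0.0750 M (fed, over 12.0 min) | all but reagent at the start; reagent goes in evenly over 12.0 min, the run ends at 12 min | 12 min |

    starting material → target (k1 = 0.093 min⁻¹)
    reagent + intermediate A → side product (k2 = 0.063 M⁻¹ min⁻¹)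
    starting material + reagent ⇌ intermediate B (K3 = 32 M⁻¹, k3 = 0.90 M⁻¹ min⁻¹)
    starting material + reagent → intermediate A (k4 = 20 M⁻¹ min⁻¹)

- the stated concentrations are those of everything mixed, before any reaction; amounts are the same in each set-up
- the feed brings no volume worth counting
- run time (north-east): 12 min

1. the set-up with the highest amount of target at the outlet or at the end, in percent of the starting material put in ("none" if the first two lie within 2 percentage points) (north-west / north-east / west / south / none)
2. amount of target at the outlet or at the end, in percent of the starting material put in, north-west
3. amount of target at the outlet or at the end, in percent of the starting material put in, north-east
4. amount of target at the outlet or at the end, in percent of the starting material put in, west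
5. amount of target at the outlet or at the end, in percent of the starting material put in, south

1. Compare the two losses of starting material at the charge. The path to intermediate A runs at 1.50 min⁻¹, far faster than the path to target at 0.093 min⁻¹.

2. Reckon the split. At the charged [reagent], 5.84% of the starting material lost becomes target. Call this the target share: the rate to target over the sum of the rates to target and to intermediate A, a selectivity.

3. Set the side paths aside for this estimate. The constant to intermediate A exceeds the forward constant to intermediate B, and the half-life of intermediate A by the side-product step alone at the charged [reagent], 150 min, is longer than the run.

4. Bracket north-east and west, which share one clock. Held at the charge, [reagent] gives the target share. Held at the leftover 0.0250 M, the charge of reagent less that of starting material, it gives 15.7%. The real [reagent] falls from the charge toward the leftover, so integrate the share over that whole span as an estimate. Commit to 9.19%.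

5. Place north-west. The tank works throughout at its outlet [reagent], the low end of the span, so expect a figure between 9.19% and 15.7%.

6. Bracket south by the fraction left. With no reagent, 32.8% remains and 67.2% becomes target. With each dose consumed on arrival at 0.006250 M min⁻¹, the reckoned starting material reaches zero at 5.98 min, which puts 25.2% in target. That floor lies above 15.7%, so choose south.

The forecast gives south, with 10.7%, 8.6%, 8.6% and 36% in the order asked, on the ground that “keeping reagent low while starting material remains favours target”.

The simulation gives 10.6% north-west, 8.53% north-east, 8.53% west and 36.3% south, so south leads. In the west tube, the path to intermediate A had done half of its turnover up to the asked time by 0.497 min, and at 6.00 min reagent stood at 38.8% of its charge, starting material at 0.785% and target at 8.37%. In south at that time, starting material still stood at 21.6% and target had reached 32.4%, and by 12.0 min target stood at 36.3%. Take the west tube with 0.30 M reagent: its target share at that charged [reagent] is 1.53%, against 5.84% at the recipe's charge, and that tube gave 1.62%.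

All constants are made up.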